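3 questions are put to this flask: how much D, J and Q it holds when the dose ends.

the same everywhere: J 0.058 M; L 58 µM
- north: Q 0.041 M (fed, over 8.0 h); run made earlier; the fed solution adds 1.0 times the starting volume
- north-east: Q 0.064 M (fed, over 8.0 h); run made earlier; the fed solution adds 1.0 times the starting volume
- flask: Q 0.0290 M (fed, over 8.0 h); the fed solution adds 1.0 times the starting volume; time 8.0 h

| run | time / h | D / % | J / % |
|---|---|---|---|
| north | 0.417 | 1.0 | 100.4 |
| north | 0.667 | 1.0 | 100.3 |
| north | 1.33 | 3.2 | 97.9 |
| north | 2.50 | 6.9 | 90.4 |
| north | 5.00 | 22.6 | 76.4 |
| north-east | 0.417 | 0.7 | 98.6 |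
| north-east | 0.667 | 0.8 | 98.3 |
| north-east | 1.33 | 5.6 | 95.8 |
| north-east | 2.50 | 11.3 | 88.2 |
| north-east | 5.00 | 30.7 | 68.1 |

(readings scatter by 1 percentage point)

- percentages count the J that a species holds: one G counts as two
- every charge counts on the volume at the start, and the solution that is fed holds the whole dose
- steps under discussion: J + L -> X; Q + X <-> E; E -> Z; Z -> L + D; J + E <-> G

- how much D the flask holds at 8.0 h, in percent of the J charged
- how much J the flask holds at 8.0 h, in percent of the J charged
- concentration of Q at 8.0 h, in M

Q is the limiting reagent, its charge being 50.0% of the J charge, and one Q goes per D. So the number to watch is r, the share of the Q charge left. D is the charge ratio times the fed share minus r, and J is the rest.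

Taken as pseudo-first-order in dissolved Q, r gains the feed and loses a·r/u of that rate, where u is the volume over the starting volume. Past a knee, r therefore runs along u over one plus a. The readings at 5.00 h give a = 4.32 in the north run and 3.69 in the north-east run, lower at the larger Q charge, both with the scatter of the readings. A straight line in one over a against the Q charge gives this flask its clearance number, the dosing time over the time constant of Q at starting volume: 4.75.

By this reckoning r in the flask starts with the slope of the feed, and D with none. The knee comes at 1.68 h, and beyond it 82.6% of the feed turns into D. D crosses the Q left near 4.27 h. At 8.0 h r stands at 34.8%, which gives D 32.6%, J 67.4% and Q 0.00504 M. After the feed, D heads for the charge ratio.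

The forecast, holding that “The rate of D formation tracks dissolved Q, with dilution”, gives D 29%, J 70% and Q 0.0061 M, lower in D and higher in Q than this reckoning.

    J + L → X (k = 4200 L mol⁻¹ min⁻¹)
    Q + X ⇌ E (K = 83.0 L mol⁻¹, k = 370 L mol⁻¹ min⁻¹)
    E → Z (k = 9.00 min⁻¹)
    Z → L + D (k = 6.30 min⁻¹)
    J + E ⇌ G, settled at all times (K = 54.0 L mol⁻¹)

At 8.0 h the flask holds D 32.2%, J 67.7% and Q 0.00515 M; the Q left, 35% of its charge, gives a = 4.63 against 4.75. The half-life of J by the path from J + L to X is 13 h at 4.69 h, longer than the dosing time, while E passes to Z with a half-life of 0.077 min at the end, and X, the resting state, holds 66.3% of the catalyst. For a neighbouring flask with 0.017 M of Q, the same line gives a = 5.27 and D 20.0%; that flask holds 20.2%.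

The readings were generated by integration on assumed constants; the scatter is artificial.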